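**Plan**

- Retrosynthesis: the C1–OH bond of ring A is cut first (phenol ← diazonium salt ← amine ← nitro group), then the diaryl ether bond C2–O, then C4–Cl, then the two C–Br bonds at C3 and C5.
- Enabling feature: in ring A (C1 OH, C2 O-aryl, C3 Br, C4 Cl, C5 Br, C6 H) the hydroxyl carbon C1 is ortho to the ether carbon C2. A nitro group at C1 therefore activates a C2–F bond toward 2,4-dibromophenoxide (ring B) and is afterwards converted into the hydroxyl group.
- An amino group at C4, para to the nitro group, directs both bromines to C3 and C5 and is then exchanged for chlorine. The fluorine is bought in with the starting material, because replacing an amine next to a nitro group by fluorine (Balz–Schiemann) is a poor reaction.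
- Forward: 3-fluoro-4-nitroaniline is dibrominated, NH2 is exchanged for Cl, the fluoride is displaced by 2,4-dibromophenol (the two preformed benzene rings are joined here), the nitro group is reduced and the amine becomes the hydroxyl. No ring is formed.
- Stereochemistry: the target has no stereocentre or other stereo element, so nothing has to be controlled.

Key step: step 5

**Step 1**
Reactants: 1 3-fluoro-4-nitroaniline
Product: 3 2,6-dibromo-3-fluoro-4-nitroaniline, via 2-bromo-5-fluoro-4-nitroaniline 2 (not isolated)
Conditions: Br2 (2.2 equiv), AcOH, 20 to 60 °C
Reagents that add atoms: bromine, BrBr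
Why: Electrophilic aromatic bromination in which the amino group directs both bromines to its two ortho positions (the para position carries the nitro group and both ortho positions are meta to it), as in the classical dibromination of 4-nitroaniline; the first bromine should enter para to fluorine (2), the second between NH2 and F.

**Step 2**
Reactants: 3 2,6-dibromo-3-fluoro-4-nitroaniline
Product: 5 1,3-dibromo-2-chloro-4-fluoro-5-nitrobenzene, via 2,6-dibromo-3-fluoro-4-nitrobenzenediazonium chloride 4 (not isolated)
Conditions: tBuONO (1.5 equiv), CuCl2 (1.2 equiv), MeCN, 60 °C
Reagents that add atoms: CuCl2 (copper dichloride), Cl[Cu]Cl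
Why: Sandmeyer chlorination under anhydrous conditions, the standard method for weakly basic 2,6-dihalo-4-nitroanilines: tert-butyl nitrite forms the diazonium ion 4, electron transfer releases N2, and the aryl radical takes a chlorine atom from CuCl2 as soon as it forms, so that 4 does not accumulate next to water or free acid that could attack the C–F carbon.

**Step 3**
Reactants: 5 1,3-dibromo-2-chloro-4-fluoro-5-nitrobenzene; 6 2,4-dibromophenol
Product: 7 1,3-dibromo-2-chloro-4-(2,4-dibromophenoxy)-5-nitrobenzene
Conditions: K2CO3 (1.5 equiv), DMF, 60 °C
Reagents that add atoms: none
Why: Nucleophilic aromatic substitution by addition–elimination (SNAr): the phenoxide of 6 adds at the C–F carbon, which is ortho to the nitro group and carries by far the best leaving group, whereas the C–Cl carbon para to the nitro group is shielded by two bromines and the bromines are meta to the nitro group and not activated.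

**Step 4**
Reactants: 7 1,3-dibromo-2-chloro-4-(2,4-dibromophenoxy)-5-nitrobenzene
Product: 8 3,5-dibromo-4-chloro-2-(2,4-dibromophenoxy)aniline
Conditions: Fe powder (5 equiv), AcOH/EtOH, 70 °C
Reagents that add atoms: none
Why: Béchamp reduction, in which iron metal in acetic acid transfers electrons and protons to the nitro group only, so that the four C–Br bonds, the C–Cl bond and the diaryl ether survive where catalytic hydrogenation would risk hydrodehalogenation.

**Step 5**
Reactants: 8 3,5-dibromo-4-chloro-2-(2,4-dibromophenoxy)aniline
Product: 10 3,5-dibromo-4-chloro-2-(2,4-dibromophenoxy)phenol, via 3,5-dibromo-4-chloro-2-(2,4-dibromophenoxy)benzenediazonium hydrogen sulfate 9 (not isolated)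
Conditions: NaNO2, conc. H2SO4/AcOH, 0–10 °C; urea; then Cu(NO3)2 (large excess), Cu2O (1 equiv), H2O, 20 °C
Reagents that add atoms: water, O
Why: Nitrosylsulfuric acid, formed from NaNO2 in concentrated H2SO4, diazotises the weakly basic, halogen-laden amine 8 to the diazonium hydrogen sulfate 9; in the aqueous copper bath monovalent copper from Cu2O reduces 9 by one electron, N2 leaves, and the aryl radical at C1 of ring A is intercepted by divalent copper, whose aquo ligand ends up on C1 as the hydroxyl group while monovalent copper is returned. The closest known reaction type is the hydroxydediazoniation of arenediazonium salts, used here in its copper-mediated room-temperature form in place of boiling the salt in dilute H2SO4. No ring closes and no stereocentre is formed; the only skeletal bond made is C1–O, which gives the target. The step needs chemoselectivity for oxygen transfer over three competitors: attack of C1 on C6' of ring B (closure to a dibenzofuran), hydrogen abstraction, and azo coupling of the new phenol with unreacted 9. Ring B is a poor acceptor because of its two bromines, and divalent copper at molar concentration should trap the radical faster than the five-membered ring can close, which is why this variant is preferred to the thermal aryl-cation pathway. Fast consumption of 9 at 20 °C in acidic solution, where the phenol stays un-ionised, leaves little chance for coupling, and the C–Br and C–Cl bonds do not react under these conditions.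

**Compound list**

1 | 3-fluoro-4-nitroaniline | Nc1ccc([N+](=O)[O-])c(F)c1 | starting material
2 | 2-bromo-5-fluoro-4-nitroaniline | Nc1cc(F)c([N+](=O)[O-])cc1Br | intermediate
3 | 2,6-dibromo-3-fluoro-4-nitroaniline | Nc1c(Br)cc([N+](=O)[O-])c(F)c1Br | intermediate
4 | 2,6-dibromo-3-fluoro-4-nitrobenzenediazonium chloride | N#[N+]c1c(Br)cc([N+](=O)[O-])c(F)c1Br.[Cl-] | intermediate
5 | 1,3-dibromo-2-chloro-4-fluoro-5-nitrobenzene | O=[N+]([O-])c1cc(Br)c(Cl)c(Br)c1F | intermediate
6 | 2,4-dibromophenol | Oc1ccc(Br)cc1Br | starting material
7 | 1,3-dibromo-2-chloro-4-(2,4-dibromophenoxy)-5-nitrobenzene | O=[N+]([O-])c1cc(Br)c(Cl)c(Br)c1Oc1ccc(Br)cc1Br | intermediate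
8 | 3,5-dibromo-4-chloro-2-(2,4-dibromophenoxy)aniline | Nc1cc(Br)c(Cl)c(Br)c1Oc1ccc(Br)cc1Br | intermediate
9 | 3,5-dibromo-4-chloro-2-(2,4-dibromophenoxy)benzenediazonium hydrogen sulfate | N#[N+]c1cc(Br)c(Cl)c(Br)c1Oc1ccc(Br)cc1Br.OS(=O)(=O)[O-] | intermediate
10 | 3,5-dibromo-4-chloro-2-(2,4-dibromophenoxy)phenol | Oc1cc(Br)c(Cl)c(Br)c1Oc1ccc(Br)cc1Br | target

**Step count**

Total steps: 5. Longest linear sequence: 5 steps (1 → 3 → 5 → 7 → 8 → 10); 6 enters at step 3.

**Steps most likely to fail**

Step 5. The reactive centre at C1 (a radical here, a cation on the thermal pathway) may add to C6' of ring B and close a dibenzofuran, or be reduced to the arene, instead of taking up oxygen. The fallback sets out from the diazonium salt 9 and returns at 10. The solution of 9 would be run into aqueous KI to give 1,3-dibromo-2-chloro-4-(2,4-dibromophenoxy)-5-iodobenzene F1; iodide and iodine capture aryl radicals at close to diffusion rate, and no phenol is present to couple. Iodine–magnesium exchange of F1 with iPrMgCl·LiCl in THF at −40 °C, which should leave the aryl bromides alone at this temperature, followed by B(OMe)3 and aqueous work-up would give [3,5-dibromo-4-chloro-2-(2,4-dibromophenoxy)phenyl]boronic acid F2. H2O2/NaOH would then oxidise the C–B bond of F2 to the phenol 10.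

Step 3. Addition of the hindered, weakly nucleophilic phenoxide at a carbon flanked by nitro and bromine may be slow, so that attack at the C–Cl carbon para to the nitro group or displacement of the nitro group gains ground. The fallback sets out from 5 and returns at 7 with the roles of the rings reversed. KOH in aqueous DMSO would exchange the fluoride of 5 for hydroxide, a small nucleophile, to give 2,4-dibromo-3-chloro-6-nitrophenol F3. Its sodium salt would be arylated with bis(2,4-dibromophenyl)iodonium chloride F4 in aqueous NaOH/dioxane at 80 °C, a ligand coupling on iodine that tolerates ortho substituents on both partners. F4 would be prepared from 1,3-dibromobenzene and iodyl sulfate, (IO)2SO4, in concentrated H2SO4 and precipitated with NaCl.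

Step 2. The diazonium ion 4 forms slowly from a very weakly basic amine between two bromines and sits in a ring made strongly electrophilic by the diazonio and nitro groups. Loss of fluoride or of an ortho bromine to chloride, or reduction to the arene, may therefore compete with chlorine transfer. The fallback sets out from 3 and returns at 7, bypassing 5. The ether bond would be made first, by heating 3 with 6 and Cs2CO3 in DMSO at 100 °C (the fluoride is still ortho to the nitro group), to give 2,6-dibromo-3-(2,4-dibromophenoxy)-4-nitroaniline F5. The Sandmeyer chlorination (tBuONO, CuCl2, MeCN, 60 °C) would then be run on F5, which no longer carries a labile fluoride and whose diazonium ion is less electron-poor.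

**Further compounds**

F1 | step 5 | 1,3-dibromo-2-chloro-4-(2,4-dibromophenoxy)-5-iodobenzene | Ic1cc(Br)c(Cl)c(Br)c1Oc1ccc(Br)cc1Br
F2 | step 5 | [3,5-dibromo-4-chloro-2-(2,4-dibromophenoxy)phenyl]boronic acid | OB(O)c1cc(Br)c(Cl)c(Br)c1Oc1ccc(Br)cc1Br
F3 | step 3 | 2,4-dibromo-3-chloro-6-nitrophenol | Oc1c(Br)c(Cl)c(Br)cc1[N+](=O)[O-]
F4 | step 3 | bis(2,4-dibromophenyl)iodonium chloride | Brc1ccc([I+]c2ccc(Br)cc2Br)c(Br)c1.[Cl-]
F5 | step 2 | 2,6-dibromo-3-(2,4-dibromophenoxy)-4-nitroaniline | Nc1c(Br)cc([N+](=O)[O-])c(Oc2ccc(Br)cc2Br)c1Br
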